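## Analysis of the target

The target 40 is a cembranolide: a 14-membered carbocycle (C1–C14, cembrane numbering) trans-fused across C1/C14 to an α-methylene-γ-butyrolactone (C15 α-carbon, C16 carbonyl, C17 exo-methylene). The large ring carries a trans 2,2,3-trisubstituted oxirane at C3/C4 (methyl C18 on C4), a secondary allylic hydroperoxide at C7 beside the exo-methylene C8=C19, an E-trisubstituted olefin C11=C12 (methyl C20 on C12) and an acetate at C13. There are six stereocentres, C1 (R), C3 (S), C4 (S), C7 (S), C13 (S) and C14 (R). C13, C14 and C1 are contiguous (the C13 and C14 oxygens anti, the C14 and C1 substituents trans on the lactone), C3/C4 lie one methylene from C1, and C7 is remote from all the others. The hydroperoxide is reduced by phosphines, tin hydrides and low-valent metals and is eliminated by base; the α-methylene lactone is a Michael acceptor; the epoxide and the allylic acetate are acid-sensitive. The difficulty is that C3/C4, C7/C8 and C11/C12 all stand at the level of a trisubstituted olefin but must end as an epoxide, a transposed allylic hydroperoxide and a plain E-olefin, so an epoxidation of a polyene would have to choose between nearly identical double bonds, and a 14-membered ring must be closed beside all of this. The strategy rests on C4: it is the only fully substituted stereocentre and sits next to the epoxide methine C3, so read backwards C4 is a tertiary alkoxide carbon and C3 a carbon that held a leaving group. That is the adduct of a carbon nucleophile with an α-chloro methyl ketone, and the bond it points to, C4–C5, lies roughly opposite the lactone and divides the molecule into two halves of similar size.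

## Retrosynthetic reasoning

**C7–O (40 to 39).** The O–C7 bond is cut and the C8=C19 olefin is returned to C7=C8, the retron of a Schenck ene reaction. Doing this last means no later reagent meets the hydroperoxide. The forward step must choose the C7=C8 olefin of 39 over C11=C12, take the hydrogen from C19 and attack one face.

**C13 acetate, C12–C20 and the C11=C12 olefin (39 to 36).** Removing the acetyl group gives 38. Its C12–C20 bond is cut to the alkenylstannane 37, and the C12–Sn and C11–H bonds are cut to the cycloalkyne 36. An alkyne at C11–C12 cannot be confused with the C7=C8 olefin, and a hydroxyl-directed trans-hydrostannation fixes both the E geometry and the position of the methyl group by mechanism rather than by ring conformation.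

**C11≡C12 (36 to 34).** The ring is opened at the triple bond by ring-closing alkyne metathesis, through the silyl ether 35 to the diyne 34. This bond is far from every stereocentre except C13, has no stereochemical outcome of its own, and the catalyst leaves olefins alone.

**C15–C17 (34 to 31).** The exo-methylene carbon is removed to give 31. It is introduced only after the organometallic coupling, so that no Michael acceptor meets a Grignard reagent, and before the acetate is present, because it needs a lactone enolate.

**C4–C5 and C3–O (31 to 21 and 29).** The epoxide C3–O bond and the C4–C5 bond are cut together, giving the α-chloro methyl ketone 21 and the Grignard reagent 29. The epoxide oxygen is already in the ketone, so no olefin has to be selected, and the quaternary centre C4 is set from the neighbouring C3 stereocentre. The forward reaction must add to the ketone and not to the lactone, must not enolise the ketone, must follow the Cornforth sense of 1,2-induction, and must close the oxirane with inversion at C3.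

**The enyne half (29 to 22).** The magnesium of 29 goes back to the bromide 28 and the alcohol 27. In 27 the C6–C7 and C8–C19 bonds are cut together: methyl and a metal are added syn across the terminal alkyne of the diyne 24 and the alkenyl metal is alkylated by a two-carbon epoxide electrophile, which fixes the E geometry of C7=C8. The C8–C9 bond of 24 is cut to an acetylide and the tosylate 23 of pent-3-yn-1-ol 22.

**C4–C18, C3–Cl and C4–O (21 to 15).** The methyl group C18 is cut from C4 (a methyl nucleophile on an aldehyde, then oxidation of 20). The C3–Cl bond is cut by organocatalytic α-chlorination of the aldehyde 18, where the catalyst and not C1 decides the configuration. The C4 oxygen is traced through 17 to the terminal olefin of 15 by hydroboration.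

**C12–C13 (15 to 12 and 13).** The silyl ether 15 comes from the carbinol 14, whose C12–C13 bond is cut to the aldehyde 12 and the propynyl Grignard reagent 13. The C14 oxygen directs the addition to the anti carbinol.

**C1–C2 (12 to 7 and 8).** The aldehyde 12 is traced through 11 to the silyl ether 10, whose C1–C2 bond is cut to the butenolide 7 and the allyl Grignard reagent 8. The conjugate addition enters anti to the C14 substituent and so sets C1.

**C14 from the chiral pool (7 to 1).** The butenolide 7 comes from the saturated lactone 4 by dehydrogenation, and 4 from D-glutamic acid 1 through 2 and 3. The amino acid supplies C14, from which C1 and C13 are then derived.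

## Alternatives that were turned down

**Alternative 1: three-component coupling on a chiral-pool butenolide.** The disconnection cuts C1–C2 and C15–C17 on the lactone ring. In the forward step a vinyl copper reagent adds to C1 of the (R)-trityloxymethyl butenolide A2 anti to the C14 substituent, and the enolate is trapped at C15 by formaldehyde A3 to give the all-trans hydroxymethyl vinyl lactone A1. In its favour, one step makes two C–C bonds, relays C14 to C1, and puts C17 in place so that no late enolate chemistry is needed next to an epoxide. Against it, this is a fragment-level move: the quaternary epoxide carbon C4, the differentiation of the three olefin-level sites and the ring closure are left untouched. The vinyl group supplies only C2 and C3, so the epoxide would have to come from an olefination and an epoxidation, which meets the choice between C3=C4 and C7=C8. The β-hydroxymethyl lactone would also have to be carried, protected, through the whole middle of the route, where it can eliminate or undergo retro-aldol cleavage. On C1 it is as strong as the chosen route, which uses the same anti addition, and on C17 it is one step shorter and avoids a strong base late on. The chosen strategy offers in exchange a defined answer for C3/C4 and carries less functionality through the coupling.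

**Alternative 2: late palladium cyclocarbonylation to the α-methylene lactone.** The disconnection cuts C15–C16 and C16–O, so the lactone carbonyl is removed. In the forward step the macrocyclic homopropargylic alcohol A5 (C14 hydroxyl, ethynyl group on C1) takes up carbon monoxide A6 on a divalent palladium catalyst; the alkoxycarbonyl palladium adds across the alkyne and protonolysis gives the macrocyclic α-methylene lactone A4. In its favour, C15, C16, C17 and the five-membered ring appear in one catalytic step at a late stage, so the Michael acceptor is never carried and no enolate is needed. Against it, without the lactone ring the C14/C1 relationship must be set in an open chain rather than by addition to a rigid butenolide. The terminal alkyne on C1 is incompatible with an alkyne-metathesis ring closure and with hydrostannation unless it is masked. The halide and acid promoters common in such carbonylations threaten the trisubstituted epoxide. The C3/C4 problem is again not addressed. It is stronger on step economy for the lactone and on handling of the acceptor. The chosen strategy offers instead the lactone as stereochemical template from the first stereoselective step (C1 and C13 both from C14) and a solution for C4.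

**Alternative 3: nickel reductive ynal macrocyclisation at C12–C13.** The disconnection cuts the ring bond C12–C13. In the forward step the ynal A8 (aldehyde C13 on the lactone, methyl-capped C11≡C12 alkyne at the other chain end) is coupled by a zerovalent nickel catalyst to an oxanickelacycle, which triethylsilane A9 cleaves with delivery of hydrogen to C11; this gives the 14-membered E-allylic silyl ether A7. In its favour, one step closes the ring, makes the E-olefin with the methyl group on C12, sets C13 and protects it, replacing propynylation, silylation, metathesis, desilylation, hydrostannation and methylation, and it uses no tin. Against it, C13 would be set during ring closure under induction from C14 in a constrained transition state whose sense and level cannot be predicted, and a wrong epimer in the macrocycle is hard to correct. The regiochemistry of alkyne insertion (C12 against C11, which would give an exocyclic olefin in a 15-membered ring) depends on ligand and ring size. The ynal is an epimerisable α-acyloxy aldehyde that must be made late beside the epoxide, and low-valent nickel can insert into epoxides. It is clearly stronger on step count in the endgame. The chosen strategy offers C13 set in an open chain where it can be corrected by oxidation and reduction, an olefin geometry fixed by a mechanism-based trans-addition, and a ring closure whose only selectivity issue is ring against oligomer. This alternative is also only an endgame variant: it still needs the epoxide answer that the chosen key step supplies.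

Key step: step 19

## Remarks and assumptions

- Positions are numbered as in cembrane: C1 lactone β-carbon, C14 lactone O–CH, C15/C16/C17 lactone α-carbon, carbonyl and exo-methylene, C18, C19 and C20 the methyl carbons on C4, C8 and C12.
- Assumption: in step 12 the enantiomer of trans-2,5-diphenylpyrrolidine is used that delivers the (3R) chloride; the sense is set by the catalyst and either enantiomer can be used.
- Compound 3 is also an article of commerce; buying it would remove steps 1 and 2.
- TBDPS = tert-butyldiphenylsilyl, TES = triethylsilyl, 9-BBN = 9-borabicyclo[3.3.1]nonane, DMAP = 4-(dimethylamino)pyridine.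

## Route

**Step 1**
Reactants: 1 D-glutamic acid
Product: 2 (R)-5-oxotetrahydrofuran-2-carboxylic acid
Conditions: NaNO2, aq. HCl, 0 to 23 °C
Reagents that add atoms: none
Why: Deaminative lactonisation: diazotisation, displacement of nitrogen by the neighbouring carboxylate and ring opening by the γ-carboxyl group give the lactone with net retention at C14 (double inversion).

**Step 2**
Reactants: 2 (R)-5-oxotetrahydrofuran-2-carboxylic acid
Product: 3 (R)-5-(hydroxymethyl)dihydrofuran-2(3H)-one
Conditions: BH3·SMe2, THF, 0 to 23 °C; MeOH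
Reagents that add atoms: none
Why: Borane reduces the free carboxylic acid much faster than the lactone (chemoselective borane reduction).

**Step 3**
Reactants: 3 (R)-5-(hydroxymethyl)dihydrofuran-2(3H)-one
Product: 4 (R)-5-[(TBDPS-oxy)methyl]dihydrofuran-2(3H)-one
Conditions: t-BuPh2SiCl, imidazole, DMF, 23 °C
Reagents that add atoms: tert-butyl(chloro)diphenylsilane, CC(C)(C)[Si](Cl)(c1ccccc1)c1ccccc1
Why: Silylation of the primary alcohol; the bulky silyl ether later shields one face of the butenolide.

**Step 4**
Reactants: 4 (R)-5-[(TBDPS-oxy)methyl]dihydrofuran-2(3H)-one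
Product: 7 (R)-5-[(TBDPS-oxy)methyl]furan-2(5H)-one, via selenide 5 (not isolated), via selenoxide 6 (not isolated)
Conditions: LiN(iPr)2, THF, −78 °C; PhSeBr; then 30% H2O2, pyridine, CH2Cl2, 0 to 23 °C
Reagents that add atoms: none
Why: α-Selenenylation of the lactone enolate, oxidation and syn elimination of the selenoxide toward the only β-hydrogens give the conjugated butenolide (selenoxide elimination); C14 is not touched.

**Step 5**
Reactants: 7 (R)-5-[(TBDPS-oxy)methyl]furan-2(5H)-one; 8 allylmagnesium bromide
Product: 10 (4R,5R)-4-allyl-5-[(TBDPS-oxy)methyl]dihydrofuran-2(3H)-one, via silyl ketene acetal 9 (not isolated)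
Conditions: CuBr·SMe2, Me3SiCl, THF, −78 °C; aq. NH4Cl
Reagents that add atoms: none
Why: Copper-mediated 1,4-addition of the allyl group, accelerated by the chlorosilane, should enter anti to the silyloxymethyl group on C14 and so set C1 (R) trans to C14; the silyl ketene acetal is hydrolysed on work-up.

**Step 6**
Reactants: 10 (4R,5R)-4-allyl-5-[(TBDPS-oxy)methyl]dihydrofuran-2(3H)-one
Product: 11 (4R,5R)-4-allyl-5-(hydroxymethyl)dihydrofuran-2(3H)-one
Conditions: Bu4NF, AcOH, THF, 0 to 23 °C
Reagents that add atoms: none
Why: Fluoride cleaves the silyl ether; the acetic acid buffer suppresses acyl migration of the γ-lactone.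

**Step 7**
Reactants: 11 (4R,5R)-4-allyl-5-(hydroxymethyl)dihydrofuran-2(3H)-one
Product: 12 (2R,3R)-3-allyl-5-oxotetrahydrofuran-2-carbaldehyde
Conditions: Dess–Martin periodinane, NaHCO3, CH2Cl2, 0 to 23 °C
Reagents that add atoms: none
Why: Buffered Dess–Martin oxidation gives the α-acyloxy aldehyde without base, so C14 should not epimerise; the aldehyde is used at once.

**Step 8**
Reactants: 12 (2R,3R)-3-allyl-5-oxotetrahydrofuran-2-carbaldehyde; 13 prop-1-yn-1-ylmagnesium bromide
Product: 14 (4R,5R)-4-allyl-5-[(1S)-1-hydroxybut-2-yn-1-yl]dihydrofuran-2(3H)-one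
Conditions: THF, −78 °C; aq. NH4Cl
Reagents that add atoms: none
Why: Alkynyl Grignard addition under polar Felkin–Anh (Cornforth) control: the C14–O bond lies anti to the nucleophile, which passes the C14 hydrogen, so the 13,14-anti carbinol (13S) should predominate. At −78 °C the aldehyde reacts far faster than the lactone.

**Step 9**
Reactants: 14 (4R,5R)-4-allyl-5-[(1S)-1-hydroxybut-2-yn-1-yl]dihydrofuran-2(3H)-one
Product: 15 (4R,5R)-4-allyl-5-[(1S)-1-(TES-oxy)but-2-yn-1-yl]dihydrofuran-2(3H)-one
Conditions: Et3SiCl, imidazole, DMF, 0 °C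
Reagents that add atoms: chlorotriethylsilane, CC[Si](Cl)(CC)CC
Why: Silylation of the secondary propargylic alcohol; the TES group survives the organometallic steps and can later be removed without acid strong enough to open the epoxide.

**Step 10**
Reactants: 15 (4R,5R)-4-allyl-5-[(1S)-1-(TES-oxy)but-2-yn-1-yl]dihydrofuran-2(3H)-one
Product: 17 (4R,5R)-4-(3-hydroxypropyl)-5-[(1S)-1-(TES-oxy)but-2-yn-1-yl]dihydrofuran-2(3H)-one, via alkylborane 16 (not isolated)
Conditions: 9-BBN, THF, 0 to 23 °C; 30% H2O2, aq. NaOAc, 0 to 23 °C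
Reagents that add atoms: hydrogen peroxide, OO
Why: Anti-Markovnikov hydroboration; 9-BBN reacts with the monosubstituted alkene much faster than with the internal alkyne or the lactone, and the buffered oxidation spares lactone and silyl ether.

**Step 11**
Reactants: 17 (4R,5R)-4-(3-hydroxypropyl)-5-[(1S)-1-(TES-oxy)but-2-yn-1-yl]dihydrofuran-2(3H)-one
Product: 18 3-[(2R,3R)-5-oxo-2-[(1S)-1-(TES-oxy)but-2-yn-1-yl]tetrahydrofuran-3-yl]propanal
Conditions: Dess–Martin periodinane, NaHCO3, CH2Cl2, 0 to 23 °C
Reagents that add atoms: none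
Why: Dess–Martin oxidation of the primary alcohol to the C4 aldehyde.

**Step 12**
Reactants: 18 3-[(2R,3R)-5-oxo-2-[(1S)-1-(TES-oxy)but-2-yn-1-yl]tetrahydrofuran-3-yl]propanal
Product: 20 (4S,5R)-4-[(2R)-2-chloro-3-hydroxybutyl]-5-[(1S)-1-(TES-oxy)but-2-yn-1-yl]dihydrofuran-2(3H)-one (carbinol epimers), via chloro aldehyde 19 (not isolated)
Conditions: N-chlorosuccinimide, trans-2,5-diphenylpyrrolidine (10 mol%), CH2Cl2, 0 °C; pentane, filtration; MeMgBr, THF, −78 °C
Reagents that add atoms: N-chlorosuccinimide, O=C1CCC(=O)N1Cl; methylmagnesium bromide, C[Mg]Br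
Why: Enamine catalysis: the C2-symmetric pyrrolidine shields one face of the enamine of 18, so chlorine should be delivered to give the (3R) chloride under catalyst control (organocatalytic α-chlorination). The labile chloro aldehyde is taken on crude, the methyl Grignard reagent attacks only the aldehyde at −78 °C, and the carbinol configuration does not matter.

**Step 13**
Reactants: 20 (4S,5R)-4-[(2R)-2-chloro-3-hydroxybutyl]-5-[(1S)-1-(TES-oxy)but-2-yn-1-yl]dihydrofuran-2(3H)-one
Product: 21 (4S,5R)-4-[(2R)-2-chloro-3-oxobutyl]-5-[(1S)-1-(TES-oxy)but-2-yn-1-yl]dihydrofuran-2(3H)-one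
Conditions: Dess–Martin periodinane, NaHCO3, CH2Cl2, 0 °C
Reagents that add atoms: none
Why: Buffered Dess–Martin oxidation converts both carbinol epimers into the one α-chloro methyl ketone without base, which protects C3 from enolisation.

**Step 14**
Reactants: 22 pent-3-yn-1-ol
Product: 23 pent-3-yn-1-yl 4-methylbenzenesulfonate
Conditions: 4-MeC6H4SO2Cl, Et3N, DMAP (cat.), CH2Cl2, 0 °C
Reagents that add atoms: 4-methylbenzenesulfonyl chloride, Cc1ccc(cc1)S(=O)(=O)Cl
Why: Sulfonylation of the primary alcohol.

**Step 15**
Reactants: 23 pent-3-yn-1-yl 4-methylbenzenesulfonate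
Product: 24 hepta-1,5-diyne
Conditions: LiC≡CH·H2NCH2CH2NH2, DMSO, 15 to 23 °C
Reagents that add atoms: lithium acetylide–ethylenediamine complex, [Li+].[C-]#C.NCCN
Why: SN2 alkylation of the acetylide at the primary sulfonate puts a terminal alkyne beside the methyl-capped one.

**Step 16**
Reactants: 24 hepta-1,5-diyne
Product: 27 (3E)-4-methylnon-3-en-7-yn-1-ol, via alkenylalane 25 (not isolated), via lithium alanate 26 (not isolated)
Conditions: Me3Al, Cp2ZrCl2 (cat.), CH2Cl2, 0 to 23 °C; evaporation; n-BuLi, THF/hexane, −78 °C; ethylene oxide, −78 to 0 °C; aq. NH4Cl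
Reagents that add atoms: trimethylaluminium, C[Al](C)C; ethylene oxide, C1CO1
Why: Zirconium-catalysed carboalumination adds methyl and aluminium syn across the terminal alkyne with aluminium at the terminus, which fixes the E geometry of C7=C8; the alanate then opens the epoxide with retention at the alkenyl carbon (Negishi carboalumination and alkenylalanate alkylation). The internal alkyne reacts much more slowly.

**Step 17**
Reactants: 27 (3E)-4-methylnon-3-en-7-yn-1-ol
Product: 28 (6E)-9-bromo-6-methylnon-6-en-2-yne
Conditions: CBr4, PPh3, CH2Cl2, 0 °C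
Reagents that add atoms: carbon tetrabromide, BrC(Br)(Br)Br
Why: Appel bromination of the primary alcohol under neutral conditions leaves the olefin geometry untouched.

**Step 18**
Reactants: 28 (6E)-9-bromo-6-methylnon-6-en-2-yne
Product: 29 [(3E)-4-methylnon-3-en-7-yn-1-yl]magnesium bromide
Conditions: Mg, BrCH2CH2Br (cat.), THF, 23 to 40 °C
Reagents that add atoms: magnesium, [Mg]
Why: Magnesium insertion into the primary homoallylic bromide; the methyl-capped alkyne has no acidic hydrogen.

**Step 19 (key step)**
Reactants: 21 (4S,5R)-4-[(2R)-2-chloro-3-oxobutyl]-5-[(1S)-1-(TES-oxy)but-2-yn-1-yl]dihydrofuran-2(3H)-one; 29 [(3E)-4-methylnon-3-en-7-yn-1-yl]magnesium bromide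
Product: 31 (4R,5R)-4-{[(2S,3S)-3-methyl-3-[(3E)-4-methylnon-3-en-7-yn-1-yl]oxiran-2-yl]methyl}-5-[(1S)-1-(TES-oxy)but-2-yn-1-yl]dihydrofuran-2(3H)-one, via chlorohydrin 30 (not isolated)
Conditions: LaCl3·2LiCl, THF, −78 °C; aq. NH4Cl; then KN(SiMe3)2, THF, −78 to 0 °C
Reagents that add atoms: none
Why: The Grignard reagent 29, made less basic and more oxophilic by LaCl3·2LiCl, adds through C5 to the ketone carbon C4 of 21; the closest known reaction type is the addition of organometallic reagents to enantioenriched α-chloro aldehydes and ketones followed by base closure of the chlorohydrin to the epoxide. C4 is set by 1,2-induction from the C3 chloride: in the Cornforth (polar Felkin–Anh) transition state the C–Cl and C=O dipoles are opposed and the nucleophile passes the C3 hydrogen and not C2, which should give the anti chlorohydrin 30 with the (4S) configuration. After a cold quench the potassium alkoxide of 30 displaces chloride in a 3-exo-tet closure with inversion at C3 (R to S), so C2 and C5 end up trans on the oxirane as in the target. The step needs chemoselectivity for the ketone over the γ-lactone, which the higher electrophilicity of the α-chloro ketone and the low temperature should secure, and addition over enolisation at C3 or C18, which the lanthanum salt is there to secure. Closing the ring in a separate operation avoids warming the magnesium chlorohydrinate, which could rearrange by a 1,2-shift. Because the epoxide comes from a ketone and not from an olefin, no choice between the C3/C4 and C7/C8 positions has to be made.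

**Step 20**
Reactants: 31 epoxy diyne (as in step 19)
Product: 34 (4R,5R)-3-methylidene-4-{[(2S,3S)-3-methyl-3-[(3E)-4-methylnon-3-en-7-yn-1-yl]oxiran-2-yl]methyl}-5-[(1S)-1-(TES-oxy)but-2-yn-1-yl]dihydrofuran-2(3H)-one, via Mannich base 32 (not isolated), via ammonium iodide 33 (not isolated)
Conditions: LiN(SiMe3)2, THF, −78 °C; [Me2N=CH2]I, −78 to 0 °C; MeI, CH2Cl2/MeOH, 23 °C; aq. NaHCO3
Reagents that add atoms: N,N-dimethylmethyleneiminium iodide, C=[N+](C)C.[I-]
Why: The lactone enolate is aminomethylated at C15 (Mannich reaction with Eschenmoser's salt); quaternisation and mild base then eliminate trimethylamine to give the exo-methylene group. At −78 °C the enolate should not open the epoxide, since attack at C3 or C4 would be 4-exo or 5-endo.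

**Step 21**
Reactants: 34 α-methylene lactone diyne (as in step 20)
Product: 35 (1R,3S,4S,7E,13S,14R)-3,4-epoxy-13-(TES-oxy)-20-norcembra-7,15(17)-dien-11-yn-16,14-olide
Conditions: [Mo(≡CC6H4OMe-4)(OSiPh3)3] (cat.), 5 Å molecular sieves, toluene (high dilution), 23 to 60 °C
Reagents that add atoms: none
Why: Ring-closing alkyne metathesis of the two methyl-capped alkynes; the molybdenum alkylidyne with silanolate ligands tolerates epoxides, esters and enoates and does not touch olefins, and adsorption of the volatile by-product on the sieves drives ring closure.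

**Step 22**
Reactants: 35 cycloalkyne TES ether (as in step 21)
Product: 36 (1R,3S,4S,7E,13S,14R)-3,4-epoxy-13-hydroxy-20-norcembra-7,15(17)-dien-11-yn-16,14-olide
Conditions: Et3N·3HF, THF, 23 °C
Reagents that add atoms: none
Why: Fluoride cleaves the secondary TES ether under nearly neutral conditions that should spare the epoxide and the Michael acceptor.

**Step 23**
Reactants: 36 cycloalkyne alcohol (as in step 22)
Product: 37 (1R,3S,4S,7E,11Z,13R,14R)-3,4-epoxy-13-hydroxy-12-(tributylstannyl)-20-norcembra-7,11,15(17)-trien-16,14-olide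
Conditions: Bu3SnH, [(C5Me5)RuCl]4 (cat.), CH2Cl2, 23 °C
Reagents that add atoms: tributylstannane, CCCC[SnH](CCCC)CCCC
Why: Ruthenium-catalysed trans-hydrostannation: hydrogen bonding of the C13 hydroxyl to the chloride ligand directs tin to the proximal carbon C12 and hydrogen to C11 on the opposite side, so C10 and C13 become trans on the ring olefin. The C13 descriptor changes to R only because tin outranks oxygen-bearing carbon.

**Step 24**
Reactants: 37 alkenylstannane (as in step 23)
Product: 38 (1R,3S,4S,7E,11E,13S,14R)-3,4-epoxy-13-hydroxycembra-7,11,15(17)-trien-16,14-olide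
Conditions: MeI, Pd(PPh3)4 (cat.), Cu(O2CC4H3S) (copper thiophene-2-carboxylate), [Bu4N][Ph2PO2], DMF, 23 °C
Reagents that add atoms: iodomethane, CI
Why: Copper-assisted Stille-type methyl-for-tin exchange proceeds with retention at C12 and gives the E-trisubstituted olefin; the phosphinate traps the tin residue and the free hydroxyl is tolerated.

**Step 25**
Reactants: 38 allylic alcohol (as in step 24)
Product: 39 (1R,3S,4S,7E,11E,13S,14R)-13-acetoxy-3,4-epoxycembra-7,11,15(17)-trien-16,14-olide
Conditions: Ac2O, pyridine, DMAP (cat.), CH2Cl2, 0 to 23 °C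
Reagents that add atoms: acetic anhydride, CC(=O)OC(C)=O
Why: Acylation of the secondary allylic alcohol.

**Step 26**
Reactants: 39 acetate (as in step 25)
Product: 40 (1R,3S,4S,7S,11E,13S,14R)-13-acetoxy-3,4-epoxy-7-hydroperoxycembra-8(19),11,15(17)-trien-16,14-olide
Conditions: O2, visible light, 5,10,15,20-tetraphenylporphyrin (cat.), CH2Cl2, −20 °C
Reagents that add atoms: dioxygen, O=O
Why: Schenck ene reaction: singlet oxygen should attack the electron-rich C7=C8 olefin (C11=C12 is deactivated by the allylic acetate, the lactone olefin is electron-poor), bond to C7 and take a hydrogen from C19 on the more substituted side of the olefin (cis effect), which moves the double bond to C8=C19. C7 is set by attack on the outer face of the olefin in the macrocycle; that this face gives (7S) is an expectation and not a certainty.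

## Compound list

1 | D-glutamic acid | N[C@H](CCC(=O)O)C(=O)O | starting material
2 | (R)-5-oxotetrahydrofuran-2-carboxylic acid | OC(=O)[C@H]1CCC(=O)O1 | intermediate
3 | (R)-5-(hydroxymethyl)dihydrofuran-2(3H)-one | OC[C@H]1CCC(=O)O1 | intermediate
4 | (R)-5-[(tert-butyldiphenylsilyloxy)methyl]dihydrofuran-2(3H)-one | CC(C)(C)[Si](c1ccccc1)(c1ccccc1)OC[C@H]1CCC(=O)O1 | intermediate
5 | (5R)-5-[(tert-butyldiphenylsilyloxy)methyl]-3-(phenylselanyl)dihydrofuran-2(3H)-one (C3 epimers) | CC(C)(C)[Si](c1ccccc1)(c1ccccc1)OC[C@H]1CC([Se]c2ccccc2)C(=O)O1 | intermediate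
6 | (5R)-5-[(tert-butyldiphenylsilyloxy)methyl]-3-(phenylseleninyl)dihydrofuran-2(3H)-one (mixture of isomers) | CC(C)(C)[Si](c1ccccc1)(c1ccccc1)OC[C@H]1CC([Se](=O)c2ccccc2)C(=O)O1 | intermediate
7 | (R)-5-[(tert-butyldiphenylsilyloxy)methyl]furan-2(5H)-one | CC(C)(C)[Si](c1ccccc1)(c1ccccc1)OC[C@H]1C=CC(=O)O1 | intermediate
8 | allylmagnesium bromide | C=CC[Mg]Br | starting material
9 | tert-butyl{[(2R,3R)-3-allyl-5-(trimethylsilyloxy)-2,3-dihydrofuran-2-yl]methoxy}diphenylsilane | CC(C)(C)[Si](c1ccccc1)(c1ccccc1)OC[C@@H]1OC(O[Si](C)(C)C)=C[C@H]1CC=C | intermediate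
10 | (4R,5R)-4-allyl-5-[(tert-butyldiphenylsilyloxy)methyl]dihydrofuran-2(3H)-one | CC(C)(C)[Si](c1ccccc1)(c1ccccc1)OC[C@@H]1OC(=O)C[C@H]1CC=C | intermediate
11 | (4R,5R)-4-allyl-5-(hydroxymethyl)dihydrofuran-2(3H)-one | OC[C@@H]1OC(=O)C[C@H]1CC=C | intermediate
12 | (2R,3R)-3-allyl-5-oxotetrahydrofuran-2-carbaldehyde | O=C[C@@H]1OC(=O)C[C@H]1CC=C | intermediate
13 | prop-1-yn-1-ylmagnesium bromide | CC#C[Mg]Br | starting material
14 | (4R,5R)-4-allyl-5-[(1S)-1-hydroxybut-2-yn-1-yl]dihydrofuran-2(3H)-one | CC#C[C@H](O)[C@@H]1OC(=O)C[C@H]1CC=C | intermediate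
15 | (4R,5R)-4-allyl-5-[(1S)-1-(triethylsilyloxy)but-2-yn-1-yl]dihydrofuran-2(3H)-one | CC#C[C@H](O[Si](CC)(CC)CC)[C@@H]1OC(=O)C[C@H]1CC=C | intermediate
16 | (4R,5R)-4-[3-(9-borabicyclo[3.3.1]nonan-9-yl)propyl]-5-[(1S)-1-(triethylsilyloxy)but-2-yn-1-yl]dihydrofuran-2(3H)-one | CC#C[C@H](O[Si](CC)(CC)CC)[C@@H]1OC(=O)C[C@H]1CCCB1C2CCCC1CCC2 | intermediate
17 | (4R,5R)-4-(3-hydroxypropyl)-5-[(1S)-1-(triethylsilyloxy)but-2-yn-1-yl]dihydrofuran-2(3H)-one | CC#C[C@H](O[Si](CC)(CC)CC)[C@@H]1OC(=O)C[C@H]1CCCO | intermediate
18 | 3-[(2R,3R)-5-oxo-2-[(1S)-1-(triethylsilyloxy)but-2-yn-1-yl]tetrahydrofuran-3-yl]propanal | CC#C[C@H](O[Si](CC)(CC)CC)[C@@H]1OC(=O)C[C@H]1CCC=O | intermediate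
19 | (2R)-2-chloro-3-[(2R,3S)-5-oxo-2-[(1S)-1-(triethylsilyloxy)but-2-yn-1-yl]tetrahydrofuran-3-yl]propanal | CC#C[C@H](O[Si](CC)(CC)CC)[C@@H]1OC(=O)C[C@H]1C[C@@H](Cl)C=O | intermediate
20 | (4S,5R)-4-[(2R)-2-chloro-3-hydroxybutyl]-5-[(1S)-1-(triethylsilyloxy)but-2-yn-1-yl]dihydrofuran-2(3H)-one (carbinol epimers) | CC#C[C@H](O[Si](CC)(CC)CC)[C@@H]1OC(=O)C[C@H]1C[C@@H](Cl)C(C)O | intermediate
21 | (4S,5R)-4-[(2R)-2-chloro-3-oxobutyl]-5-[(1S)-1-(triethylsilyloxy)but-2-yn-1-yl]dihydrofuran-2(3H)-one | CC#C[C@H](O[Si](CC)(CC)CC)[C@@H]1OC(=O)C[C@H]1C[C@@H](Cl)C(C)=O | intermediate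
22 | pent-3-yn-1-ol | CC#CCCO | starting material
23 | pent-3-yn-1-yl 4-methylbenzenesulfonate | CC#CCCOS(=O)(=O)c1ccc(C)cc1 | intermediate
24 | hepta-1,5-diyne | CC#CCCC#C | intermediate
25 | dimethyl[(1E)-2-methylhept-1-en-5-yn-1-yl]alane | CC#CCC/C(C)=C/[Al](C)C | intermediate
26 | lithium butyl(dimethyl)[(1E)-2-methylhept-1-en-5-yn-1-yl]aluminate | [Li+].CC#CCC/C(C)=C/[Al-](C)(C)CCCC | intermediate
27 | (3E)-4-methylnon-3-en-7-yn-1-ol | CC#CCC/C(C)=C/CCO | intermediate
28 | (6E)-9-bromo-6-methylnon-6-en-2-yne | CC#CCC/C(C)=C/CCBr | intermediate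
29 | [(3E)-4-methylnon-3-en-7-yn-1-yl]magnesium bromide | CC#CCC/C(C)=C/CC[Mg]Br | intermediate
30 | (4S,5R)-4-[(2R,3S,6E)-2-chloro-3-hydroxy-3,7-dimethyldodec-6-en-10-yn-1-yl]-5-[(1S)-1-(triethylsilyloxy)but-2-yn-1-yl]dihydrofuran-2(3H)-one | CC#C[C@H](O[Si](CC)(CC)CC)[C@@H]1OC(=O)C[C@H]1C[C@@H](Cl)[C@@](C)(O)CC/C=C(\C)CCC#CC | intermediate
31 | (4R,5R)-4-{[(2S,3S)-3-methyl-3-[(3E)-4-methylnon-3-en-7-yn-1-yl]oxiran-2-yl]methyl}-5-[(1S)-1-(triethylsilyloxy)but-2-yn-1-yl]dihydrofuran-2(3H)-one | CC#C[C@H](O[Si](CC)(CC)CC)[C@@H]1OC(=O)C[C@H]1C[C@@H]1O[C@@]1(C)CC/C=C(\C)CCC#CC | intermediate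
32 | 3-[(dimethylamino)methyl] derivative of 31 (C15 epimers) | CC#C[C@H](O[Si](CC)(CC)CC)[C@@H]1OC(=O)C(CN(C)C)[C@H]1C[C@@H]1O[C@@]1(C)CC/C=C(\C)CCC#CC | intermediate
33 | 3-[(trimethylammonio)methyl] derivative of 31, iodide (C15 epimers) | CC#C[C@H](O[Si](CC)(CC)CC)[C@@H]1OC(=O)C(C[N+](C)(C)C)[C@H]1C[C@@H]1O[C@@]1(C)CC/C=C(\C)CCC#CC.[I-] | intermediate
34 | (4R,5R)-3-methylidene-4-{[(2S,3S)-3-methyl-3-[(3E)-4-methylnon-3-en-7-yn-1-yl]oxiran-2-yl]methyl}-5-[(1S)-1-(triethylsilyloxy)but-2-yn-1-yl]dihydrofuran-2(3H)-one | CC#C[C@H](O[Si](CC)(CC)CC)[C@@H]1OC(=O)C(=C)[C@H]1C[C@@H]1O[C@@]1(C)CC/C=C(\C)CCC#CC | intermediate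
35 | (1R,3S,4S,7E,13S,14R)-3,4-epoxy-13-(triethylsilyloxy)-20-norcembra-7,15(17)-dien-11-yn-16,14-olide (trans-fused lactone) | C1C#C[C@H](O[Si](CC)(CC)CC)[C@@H]2OC(=O)C(=C)[C@H]2C[C@@H]2O[C@@]2(C)CC/C=C(\C)C1 | intermediate
36 | (1R,3S,4S,7E,13S,14R)-3,4-epoxy-13-hydroxy-20-norcembra-7,15(17)-dien-11-yn-16,14-olide | C1C#C[C@H](O)[C@@H]2OC(=O)C(=C)[C@H]2C[C@@H]2O[C@@]2(C)CC/C=C(\C)C1 | intermediate
37 | (1R,3S,4S,7E,11Z,13R,14R)-3,4-epoxy-13-hydroxy-12-(tributylstannyl)-20-norcembra-7,11,15(17)-trien-16,14-olide | C1/C=C(\[Sn](CCCC)(CCCC)CCCC)[C@H](O)[C@@H]2OC(=O)C(=C)[C@H]2C[C@@H]2O[C@@]2(C)CC/C=C(\C)C1 | intermediate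
38 | (1R,3S,4S,7E,11E,13S,14R)-3,4-epoxy-13-hydroxycembra-7,11,15(17)-trien-16,14-olide | C1/C=C(\C)[C@H](O)[C@@H]2OC(=O)C(=C)[C@H]2C[C@@H]2O[C@@]2(C)CC/C=C(\C)C1 | intermediate
39 | (1R,3S,4S,7E,11E,13S,14R)-13-acetoxy-3,4-epoxycembra-7,11,15(17)-trien-16,14-olide | C1/C=C(\C)[C@H](OC(C)=O)[C@@H]2OC(=O)C(=C)[C@H]2C[C@@H]2O[C@@]2(C)CC/C=C(\C)C1 | intermediate
40 | (1R,3S,4S,7S,11E,13S,14R)-13-acetoxy-3,4-epoxy-7-hydroperoxycembra-8(19),11,15(17)-trien-16,14-olide (CNP0166375.1) | C=C1CC/C=C(\C)[C@H](OC(C)=O)[C@@H]2OC(=O)C(=C)[C@H]2C[C@@H]2O[C@@]2(C)CC[C@@H]1OO | target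

## Step count and least certain steps

Total: 26 steps. Longest linear sequence: 21 steps (steps 1–13 and 19–26); the enyne half takes steps 14–18.

**Step 19 (key step).** The most likely failures are insufficient 1,2-induction at C4 (a methyl ketone discriminates less than an aldehyde between the Cornforth rotamers), enolisation with loss of the C3 configuration, and competing attack on the lactone.
Fallback: the epoxide is made by reagent-controlled epoxidation of an olefin that has no competitor, and the two halves are joined at C6–C7 by cross-coupling. It sets out from 15 and returns at 31.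
- Lemieux–Johnson cleavage of the allyl group of 15 (OsO4 cat., NaIO4, 2,6-lutidine) gives the C3 aldehyde F1.
- Wittig reaction with Ph3P=C(CH3)CHO gives the (E)-enal F2, and methylenation with Ph3P=CH2 gives the diene F3.
- 9-BBN adds to the terminal vinyl group to give the alkylborane F4, and buffered peroxide oxidation gives the homoallylic alcohol F5.
- Shi epoxidation of the only olefin of F5, with KHSO5 and the enantiomer of the fructose-derived ketone, gives the (3S,4S)-epoxy alcohol F6, and I2/PPh3/imidazole gives the iodide F7.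
- Separately, the alane 25 (from 24 as in step 16) is quenched with iodine to the alkenyl iodide F8.
- Zinc insertion into F7 (Zn, LiCl, THF) gives the alkylzinc iodide F9, and Negishi coupling with F8 (Pd(PPh3)4) gives 31 with the E geometry retained.

This takes seven operations in place of the six of steps 10–13, 18 and 19.

**Step 26.** Hydrogen abstraction may occur from C6 instead of C19, which would place the hydroperoxide on C8; attack may occur on both faces at C7; and some oxidation at C11=C12 is possible.
Fallback for the facial problem: C7 is set by a reagent and the peroxide is brought in by substitution. It sets out from 39 and returns at 40.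
- The photooxygenation is worked up with Ac2O/pyridine/DMAP, which dehydrates 40 and its C7 epimer F10 alike to the enone F11; a tertiary C8 hydroperoxide cannot dehydrate and is separated.
- 1,2-Reduction with a CBS oxazaborolidine and BH3·SMe2, the catalyst enantiomer chosen for this outcome, gives the (7R)-allylic alcohol F12.
- Mesylation gives the mesylate F13, and displacement with 2-methoxyprop-2-yl hydroperoxide and CsOH in DMF at 0 °C, with inversion, gives the (7S)-peroxy ketal F14.
- Aqueous acetic acid releases 40.

The displacement must outpace conjugate addition of the peroxide anion to the α-methylene lactone. This fallback does not correct the choice between C19 and C6 hydrogen abstraction.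

**Step 21.** Oligomerisation may compete with ring closure, and the catalyst may be lost to the epoxide or to addition of silanolate to the Michael acceptor.
Fallback: the ring is closed before the Michael acceptor exists. It sets out from 31 and returns at 35.
- Alkyne metathesis of 31 under the conditions of step 21 gives the cycloalkyne F17.
- The enolate of F17 is aminomethylated as in step 20 to the Mannich base F18, methyl iodide gives the ammonium iodide F19, and NaHCO3 eliminates it to 35.

**Step 8.** Facial selectivity in the addition to the α-acyloxy aldehyde may be low, and C14 may epimerise in the aldehyde.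
Fallback: C13 is set by a reagent instead of by C14. It sets out from 14 (with its C13 epimer F15) and returns at 14.
- The mixture of 14 and the epimer F15 is oxidised with Dess–Martin periodinane to the ynone F16.
- Asymmetric transfer hydrogenation with RuCl(p-cymene)(TsDPEN) in HCO2H/Et3N, the ligand enantiomer chosen to deliver the (13S) carbinol, gives 14.

## Further compounds

F1 | step 19 | 2-[(2R,3R)-5-oxo-2-[(1S)-1-(triethylsilyloxy)but-2-yn-1-yl]tetrahydrofuran-3-yl]acetaldehyde | CC#C[C@H](O[Si](CC)(CC)CC)[C@@H]1OC(=O)C[C@H]1CC=O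
F2 | step 19 | (2E)-2-methyl-4-[(2R,3R)-5-oxo-2-[(1S)-1-(triethylsilyloxy)but-2-yn-1-yl]tetrahydrofuran-3-yl]but-2-enal | CC#C[C@H](O[Si](CC)(CC)CC)[C@@H]1OC(=O)C[C@H]1C/C=C(\C)C=O
F3 | step 19 | (4R,5R)-4-[(2E)-3-methylpenta-2,4-dien-1-yl]-5-[(1S)-1-(triethylsilyloxy)but-2-yn-1-yl]dihydrofuran-2(3H)-one | CC#C[C@H](O[Si](CC)(CC)CC)[C@@H]1OC(=O)C[C@H]1C/C=C(\C)C=C
F4 | step 19 | (4R,5R)-4-[(2E)-5-(9-borabicyclo[3.3.1]nonan-9-yl)-3-methylpent-2-en-1-yl]-5-[(1S)-1-(triethylsilyloxy)but-2-yn-1-yl]dihydrofuran-2(3H)-one | CC#C[C@H](O[Si](CC)(CC)CC)[C@@H]1OC(=O)C[C@H]1C/C=C(\C)CCB1C2CCCC1CCC2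
F5 | step 19 | (4R,5R)-4-[(2E)-5-hydroxy-3-methylpent-2-en-1-yl]-5-[(1S)-1-(triethylsilyloxy)but-2-yn-1-yl]dihydrofuran-2(3H)-one | CC#C[C@H](O[Si](CC)(CC)CC)[C@@H]1OC(=O)C[C@H]1C/C=C(\C)CCO
F6 | step 19 | (4R,5R)-4-{[(2S,3S)-3-(2-hydroxyethyl)-3-methyloxiran-2-yl]methyl}-5-[(1S)-1-(triethylsilyloxy)but-2-yn-1-yl]dihydrofuran-2(3H)-one | CC#C[C@H](O[Si](CC)(CC)CC)[C@@H]1OC(=O)C[C@H]1C[C@@H]1O[C@@]1(C)CCO
F7 | step 19 | (4R,5R)-4-{[(2S,3S)-3-(2-iodoethyl)-3-methyloxiran-2-yl]methyl}-5-[(1S)-1-(triethylsilyloxy)but-2-yn-1-yl]dihydrofuran-2(3H)-one | CC#C[C@H](O[Si](CC)(CC)CC)[C@@H]1OC(=O)C[C@H]1C[C@@H]1O[C@@]1(C)CCI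
F8 | step 19 | (1E)-1-iodo-2-methylhept-1-en-5-yne | I/C=C(\C)CCC#CC
F9 | step 19 | alkylzinc iodide of F7 (zinc in place of iodine on the ethyl side chain) | CC#C[C@H](O[Si](CC)(CC)CC)[C@@H]1OC(=O)C[C@H]1C[C@@H]1O[C@@]1(C)CC[Zn]I
F10 | step 26 | (7R) epimer of 40 | C=C1CC/C=C(\C)[C@H](OC(C)=O)[C@@H]2OC(=O)C(=C)[C@H]2C[C@@H]2O[C@@]2(C)CC[C@H]1OO
F11 | step 26 | (1R,3S,4S,11E,13S,14R)-13-acetoxy-3,4-epoxy-7-oxocembra-8(19),11,15(17)-trien-16,14-olide | C=C1CC/C=C(\C)[C@H](OC(C)=O)[C@@H]2OC(=O)C(=C)[C@H]2C[C@@H]2O[C@@]2(C)CCC1=O
F12 | step 26 | (1R,3S,4S,7R,11E,13S,14R)-13-acetoxy-3,4-epoxy-7-hydroxycembra-8(19),11,15(17)-trien-16,14-olide | C=C1CC/C=C(\C)[C@H](OC(C)=O)[C@@H]2OC(=O)C(=C)[C@H]2C[C@@H]2O[C@@]2(C)CC[C@H]1O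
F13 | step 26 | (7R)-7-methanesulfonate of F12 | C=C1CC/C=C(\C)[C@H](OC(C)=O)[C@@H]2OC(=O)C(=C)[C@H]2C[C@@H]2O[C@@]2(C)CC[C@H]1OS(C)(=O)=O
F14 | step 26 | (7S)-7-[(2-methoxypropan-2-yl)peroxy] derivative (peroxy ketal of 40) | C=C1CC/C=C(\C)[C@H](OC(C)=O)[C@@H]2OC(=O)C(=C)[C@H]2C[C@@H]2O[C@@]2(C)CC[C@@H]1OOC(C)(C)OC
F15 | step 8 | (4R,5R)-4-allyl-5-[(1R)-1-hydroxybut-2-yn-1-yl]dihydrofuran-2(3H)-one | CC#C[C@@H](O)[C@@H]1OC(=O)C[C@H]1CC=C
F16 | step 8 | (4R,5R)-4-allyl-5-(but-2-ynoyl)dihydrofuran-2(3H)-one | CC#CC(=O)[C@@H]1OC(=O)C[C@H]1CC=C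
F17 | step 21 | (1R,3S,4S,7E,13S,14R)-3,4-epoxy-13-(triethylsilyloxy)-20-norcembr-7-en-11-yn-16,14-olide | C1C#C[C@H](O[Si](CC)(CC)CC)[C@@H]2OC(=O)C[C@H]2C[C@@H]2O[C@@]2(C)CC/C=C(\C)C1
F18 | step 21 | 15-[(dimethylamino)methyl] derivative of F17 (C15 epimers) | C1C#C[C@H](O[Si](CC)(CC)CC)[C@@H]2OC(=O)C(CN(C)C)[C@H]2C[C@@H]2O[C@@]2(C)CC/C=C(\C)C1
F19 | step 21 | 15-[(trimethylammonio)methyl] derivative of F17, iodide (C15 epimers) | C1C#C[C@H](O[Si](CC)(CC)CC)[C@@H]2OC(=O)C(C[N+](C)(C)C)[C@H]2C[C@@H]2O[C@@]2(C)CC/C=C(\C)C1.[I-]
A1 | alternative 1 | all-trans 3-(hydroxymethyl)-4-vinyl-5-(trityloxymethyl)dihydrofuran-2(3H)-one | C(c1ccccc1)(c1ccccc1)(c1ccccc1)OC[C@@H]1OC(=O)[C@H](CO)[C@H]1C=C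
A2 | alternative 1 | (R)-5-(trityloxymethyl)furan-2(5H)-one | C(c1ccccc1)(c1ccccc1)(c1ccccc1)OC[C@H]1C=CC(=O)O1
A3 | alternative 1 | formaldehyde | C=O
A4 | alternative 2 | macrocyclic α-methylene lactone, C13 triethylsilyl ether | C1/C=C(\C)[C@H](O[Si](CC)(CC)CC)[C@@H]2OC(=O)C(=C)[C@H]2C[C@@H]2O[C@@]2(C)CC/C=C(\C)C1
A5 | alternative 2 | macrocyclic homopropargylic alcohol (C14 hydroxyl, C1 ethynyl, C13 triethylsilyl ether) | C1/C=C(\C)[C@H](O[Si](CC)(CC)CC)[C@H](O)[C@@H](C#C)C[C@@H]2O[C@@]2(C)CC/C=C(\C)C1
A6 | alternative 2 | carbon monoxide | [C-]#[O+]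
A7 | alternative 3 | 14-membered epoxy lactone, C13 triethylsilyl ether | C1/C=C(\C)[C@H](O[Si](CC)(CC)CC)[C@@H]2OC(=O)C[C@H]2C[C@@H]2O[C@@]2(C)CC/C=C(\C)C1
A8 | alternative 3 | acyclic epoxy ynal (C13 aldehyde on the lactone, methyl-capped C11≡C12 alkyne) | O=C[C@@H]1OC(=O)C[C@H]1C[C@@H]1O[C@@]1(C)CC/C=C(\C)CCC#CC
A9 | alternative 3 | triethylsilane | CC[SiH](CC)CC
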